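Both benzenoid rings are taken back to 2-alkylcyclohexane-1,3-diones, because in each coumarin C8, the ring carbon that carries the side chain, is flanked by the oxygen-bearing carbons C7 and C8a. A double intramolecular Claisen condensation of an acyclic bis(5-oxo ester), which already holds the tertiary–secondary ether, both stereocentres and the isopropenyl group, closes the two six-membered carbocycles in one operation by forming C8–C7 in each half. This precursor is reached in five steps from homoprenyl bromide: one Shi epoxide supplies both ether partners, and the keto ester arms are attached last by twofold zinc insertion and acylation. Methylation, dehydrogenation, ortho-formylation and Wittig lactonisation then complete the coumarins.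

Key step: step 6

Remark: the D-fructose-derived Shi ketone is taken to give (R)-epoxides from 2-methylalk-2-enes, so its enantiomer is specified in step 1. Three parts of epoxide 2 go into step 2 and one part is kept for step 3. From step 5 onwards every operation is carried out twice on the same molecule, once in each half.

Step 1
Reactants: 1 5-bromo-2-methylpent-2-ene
Product: 2 (3S)-3-(2-bromoethyl)-2,2-dimethyloxirane
Conditions: 1,2:4,5-di-O-isopropylidene-β-L-erythro-2,3-hexodiulo-2,6-pyranose (enantiomer of the D-fructose-derived Shi ketone, 30 mol%), KHSO5 (as 2KHSO5·KHSO4·K2SO4), K2CO3, Bu4NHSO4, Na2B4O7 buffer (pH 10.5), MeCN–CH2(OMe)2–H2O, 0 °C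
Reagents that add atoms: potassium peroxymonosulfate, [K+].[O-]S(=O)(=O)OO
Why: Shi epoxidation, in which the chiral dioxirane formed in situ from the ketone and KHSO5 transfers oxygen through a spiro transition state to one face of the trisubstituted alkene, the L-series ketone being chosen so that C3, the only stereocentre formed, should be (S), while the primary bromide is inert in the buffered medium.

Step 2
Reactants: 2 (3S)-3-(2-bromoethyl)-2,2-dimethyloxirane
Product: 3 (3S)-1-bromo-4-methylpent-4-en-3-ol
Conditions: Et2AlCl, Li(tmp) (tmp = 2,2,6,6-tetramethylpiperidide; 2.5 equiv each), PhMe, 0 °C; then aq. KNaC4H4O6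
Reagents that add atoms: none
Why: aluminium amide-mediated isomerisation of an epoxide to an allylic alcohol, in which aluminium binds the epoxide oxygen and the hindered amide removes a methyl proton in a cyclic syn-elimination that breaks only the tertiary C–O bond, so that the C3–O bond keeps its (S) configuration and the bulky, weakly nucleophilic reagent should leave the primary bromide alone.

Step 3
Reactants: 2 (3S)-3-(2-bromoethyl)-2,2-dimethyloxirane; 3 (3S)-1-bromo-4-methylpent-4-en-3-ol
Product: 4 (3S)-1-bromo-4-{[(3S)-1-bromo-4-methylpent-4-en-3-yl]oxy}-4-methylpentan-3-ol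
Conditions: 3 (3 equiv, excess recovered), BF3·OEt2 (10 mol%), CH2Cl2, −40 → −10 °C, slow addition of 2
Reagents that add atoms: none
Why: Lewis acid-catalysed alcoholysis of a trisubstituted epoxide, in which BF3 polarises the tertiary C–O bond and the hydroxyl of 3 attacks the tertiary carbon (Markovnikov opening), so that no bond at either stereocentre is broken, both (S) centres are carried over unchanged, and the diastereomer arising from residual minor enantiomers can be removed here.

Step 4
Reactants: 4 (3S)-1-bromo-4-{[(3S)-1-bromo-4-methylpent-4-en-3-yl]oxy}-4-methylpentan-3-ol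
Product: 5 tert-butyldimethylsilyl ether of 4
Conditions: TBSOTf, 2,6-lutidine, CH2Cl2, 0 °C
Reagents that add atoms: tert-butyldimethylsilyl triflate, CC(C)(C)[Si](C)(C)OS(=O)(=O)C(F)(F)F
Why: silylation of a hindered secondary alcohol with a silyl triflate and a non-nucleophilic base, giving an ether that prevents hemiketal or enol ether formation with the 1,4-related carbonyl groups made later and that withstands alkoxide, amide base and heat.

Step 5
Reactants: 5 tert-butyldimethylsilyl ether of 4; 6 methyl 5-chloro-5-oxopentanoate (two molecules, one for each alkylzinc terminus)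
Product: 8 (S,S)-bis(5-oxo ester) ether (methyl esters; silyl ether), via bis(alkylzinc bromide) 7 (not isolated)
Conditions: Zn dust (activated with BrCH2CH2Br and Me3SiCl), LiCl, THF, 50 °C; then 6 (2.6 equiv), Pd(PPh3)4 (5 mol%), THF, 0 °C → rt
Reagents that add atoms: methyl 5-chloro-5-oxopentanoate (second molecule of 6), COC(=O)CCCC(=O)Cl
Why: LiCl-promoted insertion of zinc into both primary C–Br bonds followed by twofold Negishi acylation, in which the alkylzinc bromides tolerate ether, silyl ether and ester groups and zerovalent palladium couples each of them with one molecule of the acid chloride much faster than they add to the methyl ester or to the new ketone, so that two molecules of 6 are consumed per molecule of 5 and both 5-oxo ester arms are attached without touching a stereocentre.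

Step 6
Reactants: 8 (S,S)-bis(5-oxo ester) ether (methyl esters; silyl ether)
Product: 10 (S,S)-bis(2-alkylcyclohexane-1,3-dione), via dipotassium bis(enolate) 9 (not isolated)
Conditions: KOtBu (5 equiv), THF (0.02 M), 0 °C → rt; then 1 M aq. HCl to pH 3, 0 °C
Reagents that add atoms: none
Why: tert-Butoxide enolises each ketone reversibly on both sides, and the enolate at the side-chain methylene (the future C8) adds to the ester carbonyl five bonds away and expels methoxide, after which the acidic 1,3-dione is deprotonated to salt 9, so that two C8–C7 bonds and two six-membered carbocycles should form in one operation. The closest known reaction type is the base-mediated intramolecular Claisen (Dieckmann-type) cyclisation of 5-oxoalkanoates to 2-alkylcyclohexane-1,3-diones. Each ring closes in the 6-(enolendo)-exo-trig mode. No stereocentre is created, because C2 of each dione carries two constitutionally identical ring arms, and the two existing centres lie gamma to the ketones, where they can neither enolise nor suffer beta-elimination. The step needs regioselectivity between the two enolates of each ketone and preference for ring closure over condensation between molecules: the first is set by the substrate, since the other enolate could only close a strained four-membered ring and reverts, and the second is secured by high dilution and by the thermodynamic sink of the dione enolate.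

Step 7
Reactants: 10 (S,S)-bis(2-alkylcyclohexane-1,3-dione)
Product: 11 (S,S)-bis(3-methoxy-2-alkylcyclohex-2-en-1-one)
Conditions: Me3SiCHN2 (3 equiv), MeOH–PhMe (1:4), 0 °C → rt; crude 10 used at once
Reagents that add atoms: trimethylsilyldiazomethane, C[Si](C)(C)C=[N+]=[N-]
Why: O-methylation of an acidic enol by a diazoalkane, in which the dione protonates the reagent, methanol removes the silyl group and the enolate oxygen captures the methyldiazonium ion, so that one molecule of the reagent should deliver one methyl group to each ring by O-alkylation only and, each dione being symmetric about C2, a single vinylogous ester should result per ring.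

Step 8
Reactants: 11 (S,S)-bis(3-methoxy-2-alkylcyclohex-2-en-1-one)
Product: 15 (S,S)-bis(3-methoxy-2-alkylphenol), via bis(6-phenylselanyl enone) 12 (not isolated), via bis(selenoxide) 13 (not isolated), via bis(cyclohexa-2,5-dienone) 14 (not isolated)
Conditions: LiN(iPr)2 (2.5 equiv), THF, −78 °C; PhSeCl (2.5 equiv), −78 °C; then 30% aq. H2O2 (excess), 0 °C → rt
Reagents that add atoms: none
Why: α′-selenenylation followed by selenoxide syn-elimination, in which kinetic deprotonation of each vinylogous ester at C6, trapping with PhSeCl, oxidation at selenium and loss of PhSeOH give cross-conjugated dienones that tautomerise at once to the phenols, while excess peroxide and the diisopropylamine left from the base consume PhSeOH before it can add to the isopropenyl group.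

Step 9
Reactants: 15 (S,S)-bis(3-methoxy-2-alkylphenol)
Product: 17 (S,S)-bis(3-alkyl-2-hydroxy-4-methoxybenzaldehyde), via bis(2-hydroxybenzyl alcohol) 16 (not isolated)
Conditions: MgCl2, Et3N, (CH2O)n (excess), MeCN, reflux; then aq. NH4Cl
Reagents that add atoms: paraformaldehyde (as formaldehyde), C=O
Why: magnesium-mediated ortho-formylation of phenols (Casnati–Skattebøl reaction), in which each magnesium phenoxide delivers one molecule of formaldehyde within a chelate to the only unsubstituted ortho carbon, which is also para to the methoxy group and becomes C4a, and a further formaldehyde per ring accepts hydride from the benzylic alkoxide to give the aldehyde and methanol.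

Step 10
Reactants: 17 (S,S)-bis(3-alkyl-2-hydroxy-4-methoxybenzaldehyde); 18 ethyl (triphenylphosphoranylidene)acetate (two molecules, one for each aldehyde)
Product: 20 silyl-protected (S,S)-bis(7-methoxycoumarin-8-yl) ether, via bis(ethyl 2-hydroxycinnamate) 19 (not isolated)
Conditions: 18 (3 equiv), PhNEt2, reflux (about 215 °C)
Reagents that add atoms: ethyl (triphenylphosphoranylidene)acetate (second molecule of 18), CCOC(=O)C=P(c1ccccc1)(c1ccccc1)c1ccccc1
Why: Wittig olefination with a stabilised ylide followed by thermal lactonisation, in which the cinnamates equilibrate between E and Z at this temperature and the Z isomers are drained by attack of the ortho-phenol on the ester with loss of ethanol, a sequence established for 3-alkyl-2-hydroxy-4-methoxybenzaldehydes, while the basic solvent keeps the phenol from adding to the isopropenyl group.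

Step 11
Reactants: 20 silyl-protected (S,S)-bis(7-methoxycoumarin-8-yl) ether
Product: 21 CNP0142500.1
Conditions: HF·pyridine, pyridine–THF, 0 °C → rt
Reagents that add atoms: none
Why: fluoride-induced cleavage of a silyl ether driven by the strong Si–F bond, the buffered reagent being expected to free the secondary alcohol without opening the lactones or ionising the tertiary–allylic ether.

Compound list

1 | 5-bromo-2-methylpent-2-ene | CC(C)=CCCBr | starting material
2 | (3S)-3-(2-bromoethyl)-2,2-dimethyloxirane | CC1(C)O[C@H]1CCBr | intermediate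
3 | (3S)-1-bromo-4-methylpent-4-en-3-ol | C=C(C)[C@H](CCBr)O | intermediate
4 | (3S)-1-bromo-4-{[(3S)-1-bromo-4-methylpent-4-en-3-yl]oxy}-4-methylpentan-3-ol | C=C(C)[C@H](CCBr)OC(C)(C)[C@@H](O)CCBr | intermediate
5 | tert-butyl{[(3S)-1-bromo-4-{[(3S)-1-bromo-4-methylpent-4-en-3-yl]oxy}-4-methylpentan-3-yl]oxy}dimethylsilane | C=C(C)[C@H](CCBr)OC(C)(C)[C@@H](O[Si](C)(C)C(C)(C)C)CCBr | intermediate
6 | methyl 5-chloro-5-oxopentanoate | COC(=O)CCCC(=O)Cl | starting material
7 | bis(alkylzinc bromide) of 5 (each C–Br replaced by C–ZnBr; not isolated) | C=C(C)[C@H](CC[Zn]Br)OC(C)(C)[C@@H](O[Si](C)(C)C(C)(C)C)CC[Zn]Br | intermediate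
8 | methyl (8S)-8-{[(3S)-3-(tert-butyldimethylsilyloxy)-10-methoxy-2-methyl-6,10-dioxodecan-2-yl]oxy}-9-methyl-5-oxodec-9-enoate | C=C(C)[C@H](CCC(=O)CCCC(=O)OC)OC(C)(C)[C@@H](O[Si](C)(C)C(C)(C)C)CCC(=O)CCCC(=O)OC | intermediate
9 | dipotassium bis(enolate) of 10 (not isolated) | [K+].[K+].C=C(C)[C@H](CC1=C([O-])CCCC1=O)OC(C)(C)[C@@H](O[Si](C)(C)C(C)(C)C)CC1=C([O-])CCCC1=O | intermediate
10 | 2-[(2S)-2-{[(3S)-3-(tert-butyldimethylsilyloxy)-4-(2,6-dioxocyclohexyl)-2-methylbutan-2-yl]oxy}-3-methylbut-3-en-1-yl]cyclohexane-1,3-dione | C=C(C)[C@H](CC1C(=O)CCCC1=O)OC(C)(C)[C@@H](O[Si](C)(C)C(C)(C)C)CC1C(=O)CCCC1=O | intermediate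
11 | bis(3-methoxycyclohex-2-en-1-on-2-yl) analogue of 10 (each dione as its methyl enol ether; (S,S)) | C=C(C)[C@H](CC1=C(OC)CCCC1=O)OC(C)(C)[C@@H](O[Si](C)(C)C(C)(C)C)CC1=C(OC)CCCC1=O | intermediate
12 | 11 carrying a phenylselanyl group at C6 of each ring (diastereomer mixture at C6; not isolated) | C=C(C)[C@H](CC1=C(OC)CCC([Se]c2ccccc2)C1=O)OC(C)(C)[C@@H](O[Si](C)(C)C(C)(C)C)CC1=C(OC)CCC([Se]c2ccccc2)C1=O | intermediate
13 | bis(selenoxide) of 12 (not isolated) | C=C(C)[C@H](CC1=C(OC)CCC([Se](=O)c2ccccc2)C1=O)OC(C)(C)[C@@H](O[Si](C)(C)C(C)(C)C)CC1=C(OC)CCC([Se](=O)c2ccccc2)C1=O | intermediate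
14 | bis(3-methoxycyclohexa-2,5-dien-1-on-2-yl) compound, keto tautomer of 15 (not isolated) | C=C(C)[C@H](CC1=C(OC)CC=CC1=O)OC(C)(C)[C@@H](O[Si](C)(C)C(C)(C)C)CC1=C(OC)CC=CC1=O | intermediate
15 | 2-[(2S)-2-{[(3S)-3-(tert-butyldimethylsilyloxy)-4-(2-hydroxy-6-methoxyphenyl)-2-methylbutan-2-yl]oxy}-3-methylbut-3-en-1-yl]-3-methoxyphenol | C=C(C)[C@H](Cc1c(O)cccc1OC)OC(C)(C)[C@@H](O[Si](C)(C)C(C)(C)C)Cc1c(O)cccc1OC | intermediate
16 | 15 carrying a hydroxymethyl group ortho to each phenolic OH (not isolated) | C=C(C)[C@H](Cc1c(OC)ccc(CO)c1O)OC(C)(C)[C@@H](O[Si](C)(C)C(C)(C)C)Cc1c(OC)ccc(CO)c1O | intermediate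
17 | 3-[(2S)-2-{[(3S)-3-(tert-butyldimethylsilyloxy)-4-(3-formyl-2-hydroxy-6-methoxyphenyl)-2-methylbutan-2-yl]oxy}-3-methylbut-3-en-1-yl]-2-hydroxy-4-methoxybenzaldehyde | C=C(C)[C@H](Cc1c(OC)ccc(C=O)c1O)OC(C)(C)[C@@H](O[Si](C)(C)C(C)(C)C)Cc1c(OC)ccc(C=O)c1O | intermediate
18 | ethyl (triphenylphosphoranylidene)acetate | CCOC(=O)C=P(c1ccccc1)(c1ccccc1)c1ccccc1 | starting material
19 | bis(ethyl 2-hydroxycinnamate) from 17 (each CHO converted to CH=CH–CO2Et; E/Z mixture; not isolated) | C=C(C)[C@H](Cc1c(OC)ccc(C=CC(=O)OCC)c1O)OC(C)(C)[C@@H](O[Si](C)(C)C(C)(C)C)Cc1c(OC)ccc(C=CC(=O)OCC)c1O | intermediate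
20 | 8-[(2S)-2-{[(3S)-3-(tert-butyldimethylsilyloxy)-4-(7-methoxy-2-oxo-2H-chromen-8-yl)-2-methylbutan-2-yl]oxy}-3-methylbut-3-en-1-yl]-7-methoxy-2H-chromen-2-one | C=C(C)[C@H](Cc1c(OC)ccc2ccc(=O)oc12)OC(C)(C)[C@@H](O[Si](C)(C)C(C)(C)C)Cc1c(OC)ccc2ccc(=O)oc12 | intermediate
21 | CNP0142500.1: 8-[(2S)-2-{[(3S)-3-hydroxy-4-(7-methoxy-2-oxo-2H-chromen-8-yl)-2-methylbutan-2-yl]oxy}-3-methylbut-3-en-1-yl]-7-methoxy-2H-chromen-2-one | C=C(C)[C@H](Cc1c(OC)ccc2ccc(=O)oc12)OC(C)(C)[C@@H](O)Cc1c(OC)ccc2ccc(=O)oc12 | target

Total step count: 11
Longest linear sequence: 11 steps (1 → 21)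

Steps most likely to fail

Step 3. Hydride shift in the activated epoxide (ketone formation) and epoxide oligomerisation may outrun attack by the hindered secondary alcohol. The fallback sets out from 3 and comes back at 4. It replaces the epoxide electrophile by a mercurinium ion and joins two molecules of 3. Concentrated 3 is treated with Hg(O2CCF3)2 (about 0.3 equiv) in CH2Cl2 at 0 °C. The hydroxyl of one molecule should open the mercurinium ion of another at the tertiary carbon, giving the β-alkoxyalkylmercury trifluoroacetate F1. Alkaline NaBH4 then replaces mercury by hydrogen to give 4, and unreacted 3 is recovered. No free tertiary cation is involved, and epoxide 2 then serves only as the source of 3.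

Step 6. Claisen or aldol condensation between molecules may compete with ring closure, or the reaction may stall after the first ring has closed. The fallback sets out from 8 and comes back at 10. It exchanges alkoxide enolisation for soft enolisation of an activated acyl donor. Saponification with LiOH in aqueous THF should give the bis(keto acid) F2. Coupling with 1H-benzotriazole and N,N′-diisopropylcarbodiimide gives the bis(N-acylbenzotriazole) F3. MgBr2·OEt2 and iPr2NEt in CH2Cl2 then generate the magnesium enolate of each ketone, which is C-acylated intramolecularly with loss of benzotriazole. Here too only the side-chain enolate can reach the acyl group through a six-membered ring.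

Step 8. Double selenenylation of one ring, or capture of the isopropenyl group or of the fresh phenol by electrophilic selenium or peroxide, may erode the twofold dehydrogenation. The fallback sets out from 11 and comes back at 15. It uses a Saegusa–Ito oxidation in place of selenium chemistry. Kinetic enolisation with LiN(iPr)2 and trapping with Me3SiCl should give the bis(silyl dienol ether) F4. Stoichiometric Pd(OAc)2 in MeCN then removes the silyl group and a β-hydrogen to give dienone 14, which tautomerises to 15.

Further compounds

F1 | step 3 | β-alkoxyalkylmercury trifluoroacetate from two molecules of 3 (mixture at the mercurated quaternary carbon) | C=C(C)[C@H](CCBr)OC(C)(C[Hg]OC(=O)C(F)(F)F)[C@@H](O)CCBr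
F2 | step 6 | bis(5-oxo acid) corresponding to 8 | C=C(C)[C@H](CCC(=O)CCCC(=O)O)OC(C)(C)[C@@H](O[Si](C)(C)C(C)(C)C)CCC(=O)CCCC(=O)O
F3 | step 6 | bis(N-acylbenzotriazole) of F2 | C=C(C)[C@H](CCC(=O)CCCC(=O)n1nnc2ccccc21)OC(C)(C)[C@@H](O[Si](C)(C)C(C)(C)C)CCC(=O)CCCC(=O)n1nnc2ccccc21
F4 | step 8 | bis(2-trimethylsilyloxy-4-methoxycyclohexa-1,3-diene) from 11 | C=C(C)[C@H](CC1=C(OC)CCC=C1O[Si](C)(C)C)OC(C)(C)[C@@H](O[Si](C)(C)C(C)(C)C)CC1=C(OC)CCC=C1O[Si](C)(C)C
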